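The synthesis rests on cutting both C3–O bonds of the two catechol rings (each benzene ring numbered C1 at the ethane linker, C3 and C4 at oxygen, C5 at the carbon bonded to cyclopentane carbon C1'). One late operation with 2-iodoxybenzoic acid oxidises a bis(phenol) in both directions to the bis(ortho-quinone). It exploits that, of the two carbons ortho to each C4 oxygen, only C3 bears hydrogen: C5 is blocked by quaternary C1' and the para carbon C1 by the linker. The precursor is a C2-symmetric bibenzyl bis(phenol) with an (S)-1,2,2-trimethylcyclopentyl group ortho to each hydroxyl. It comes from 4,4'-dihydroxybibenzyl by double Mitsunobu etherification, double aromatic Claisen rearrangement with chirality transfer, and hydrogenation.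

Key step: step 7

Remark on the chemistry: in step 3 the alkenyl arm of the enone is assumed to act as the larger carbonyl substituent, which with the (S)-oxazaborolidine predicts the (1R)-alcohol; the sense and the enantiopurity are to be confirmed (chiral GC, Mosher esters) before the alcohol is carried on.

Step 1
Reactants: 1 3-ethoxycyclopent-2-en-1-one
Product: 3 3-ethoxy-5,5-dimethylcyclopent-2-en-1-one, via 3-ethoxy-5-methylcyclopent-2-en-1-one 2 (not isolated)
Conditions: LDA (commercial solution, 1.1 equiv), THF, −78 °C, then MeI (1.1 equiv), −78 to −20 °C; LDA (1.3 equiv), −78 °C, then MeI (2.0 equiv), DMPU, −78 °C to rt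
Reagents that add atoms: iodomethane, CI
Why: Kinetic deprotonation of the vinylogous ester at the alpha' carbon C5 and SN2 methylation, run twice in one flask (Stork–Danheiser-type alkylation), should put both methyl groups on the carbon that will later flank the quaternary centre.

Step 2
Reactants: 3 3-ethoxy-5,5-dimethylcyclopent-2-en-1-one
Product: 5 3,4,4-trimethylcyclopent-2-en-1-one, via 3-ethoxy-1,5,5-trimethylcyclopent-2-en-1-ol 4 (not isolated)
Conditions: MeLi (1.5 equiv), Et2O, −78 to 0 °C; then 2 M aq HCl, 0 °C to rt
Reagents that add atoms: methyllithium, [Li]C; water, O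
Why: 1,2-Addition of methyllithium to the vinylogous ester carbonyl and acid hydrolysis with allylic transposition (Stork–Danheiser enone transposition) should move the carbonyl to the former ethoxy carbon and leave the new methyl on the alkene carbon next to the gem-dimethyl group.

Step 3
Reactants: 5 3,4,4-trimethylcyclopent-2-en-1-one
Product: 6 (1R)-3,4,4-trimethylcyclopent-2-en-1-ol
Conditions: (S)-2-methyl-CBS-oxazaborolidine (0.2 equiv), catecholborane (1.6 equiv), toluene, −78 °C; MeOH quench, 1 M aq NaOH wash
Reagents that add atoms: none
Why: Corey–Bakshi–Shibata reduction, in which the ketone binds the catalyst boron anti to its larger alkenyl arm and hydride is delivered within the complex to one carbonyl face, should set the (1R)-carbinol, the only stereocentre in the route that is set by a reagent.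

Step 4
Reactants: 6 (1R)-3,4,4-trimethylcyclopent-2-en-1-ol; 7 4,4'-dihydroxybibenzyl
Product: 8 1,2-bis(4-{[(1S)-3,4,4-trimethylcyclopent-2-en-1-yl]oxy}phenyl)ethane
Conditions: 6 (2.6 equiv), PPh3 (2.8 equiv), DIAD (2.8 equiv), toluene, −20 °C to rt
Reagents that add atoms: none
Why: Double Mitsunobu etherification, in which each phenoxide displaces the alkoxyphosphonium group by SN2 with inversion, should turn the (1R)-carbinol into the (1S)-aryl ether; SN2' attack is disfavoured because the far allylic carbon is fully substituted and adjoins the gem-dimethyl carbon.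

Step 5
Reactants: 8 1,2-bis(4-{[(1S)-3,4,4-trimethylcyclopent-2-en-1-yl]oxy}phenyl)ethane
Product: 9 4,4'-(ethane-1,2-diyl)bis{2-[(1S)-1,5,5-trimethylcyclopent-2-en-1-yl]phenol}
Conditions: PhNEt2 (degassed), 195 °C, sealed tube, Ar
Reagents that add atoms: none
Why: Double aromatic Claisen rearrangement, a concerted suprafacial [3,3] shift through the boat-like transition state imposed by the five-membered ring, should deliver the ortho carbon to the methyl-bearing alkene carbon on the face that carried oxygen, so that each (1S)-ether centre is relayed to a (1S)-benzylic quaternary carbon before tautomerisation restores the phenol; the para carbon is blocked by the linker and the basic solvent suppresses ionisation.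

Step 6
Reactants: 9 4,4'-(ethane-1,2-diyl)bis{2-[(1S)-1,5,5-trimethylcyclopent-2-en-1-yl]phenol}
Product: 10 4,4'-(ethane-1,2-diyl)bis{2-[(1S)-1,2,2-trimethylcyclopentyl]phenol}
Conditions: H2 (3 atm), 10% Pd/C, EtOAc/EtOH, rt
Reagents that add atoms: none
Why: Heterogeneous catalytic hydrogenation of the two cis-disubstituted cyclopentene double bonds creates and touches no stereocentre and leaves the phenols and the linker alone; crystallisation of 10 is the planned point for removing any meso diastereomer that imperfect enantiopurity of 6 would bring in.

Step 7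
Reactants: 10 4,4'-(ethane-1,2-diyl)bis{2-[(1S)-1,2,2-trimethylcyclopentyl]phenol}; 11 2-iodoxybenzoic acid
Product: 12 5,5'-(ethane-1,2-diyl)bis{3-[(1S)-1,2,2-trimethylcyclopentyl]cyclohexa-3,5-diene-1,2-dione}, the bis(ortho-quinone)
Conditions: 11 (2.3 equiv), DMF, rt, dark, Ar; cold EtOAc/aq NaHCO3 work-up, crude 12 used at once
Reagents that add atoms: 2-iodoxybenzoic acid, O=C1OI(=O)(O)c2ccccc12
Why: Each phenol oxygen of 10 exchanges onto the pentavalent iodine of 11 with loss of water, and the aryloxy-iodane passes an iodine-bound oxygen to the adjacent ortho carbon C3 through a cyclic intramolecular transition state, iodine dropping to the trivalent state; tautomerisation to the iodine-bound catechol and a second two-electron transfer then release the ortho-quinone and 2-iodobenzoic acid, in which iodine is monovalent, so one equivalent of 11 is consumed per ring. The closest known reaction type is the ortho-selective oxidation of electron-rich phenols to ortho-quinones with 2-iodoxybenzoic acid, well established for 2-tert-alkyl-4-alkylphenols. No ring is closed and no stereocentre is made; the two C1' centres carry no hydrogen and are untouched. The selectivity needed is regiochemical, C3 against C5 and C1, and the substrate secures it: oxygen can only be delivered to an ortho carbon, C5 is occupied by C1' and the para carbon C1 by the linker. Chemoselectivity over the benzylic CH2 groups of the linker is expected at room temperature, where benzylic oxidation by this reagent should not compete, and the bulky C1' group beside the new C4 carbonyl shields each quinone from dimerisation. The two rings are insulated by the saturated linker and should react independently, so a slight excess of oxidant should drive both to completion.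

Step 8
Reactants: 12 5,5'-(ethane-1,2-diyl)bis{3-[(1S)-1,2,2-trimethylcyclopentyl]cyclohexa-3,5-diene-1,2-dione}
Product: 13 5,5'-(ethane-1,2-diyl)bis{3-[(1S)-1,2,2-trimethylcyclopentyl]benzene-1,2-diol}, the target
Conditions: Na2S2O4 (6 equiv), THF/H2O (degassed), rt, Ar; dilute HCl to pH 4
Reagents that add atoms: none
Why: Dithionite reduction of each ortho-quinone by two electrons and two protons (the standard reductive work-up of ortho-quinones to catechols) should give the bis(catechol) without touching the stereocentres, oxygen being excluded because the product is air-sensitive.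

Compound list
1 | 3-ethoxycyclopent-2-en-1-one | CCOC1=CC(=O)CC1 | starting material
2 | 3-ethoxy-5-methylcyclopent-2-en-1-one (racemic) | CCOC1=CC(=O)C(C)C1 | intermediate
3 | 3-ethoxy-5,5-dimethylcyclopent-2-en-1-one | CCOC1=CC(=O)C(C)(C)C1 | intermediate
4 | 3-ethoxy-1,5,5-trimethylcyclopent-2-en-1-ol (racemic, formed as its lithium alkoxide) | CCOC1=CC(C)(O)C(C)(C)C1 | intermediate
5 | 3,4,4-trimethylcyclopent-2-en-1-one | CC1=CC(=O)CC1(C)C | intermediate
6 | (1R)-3,4,4-trimethylcyclopent-2-en-1-ol | O[C@H]1C=C(C)C(C)(C)C1 | intermediate
7 | 4,4'-dihydroxybibenzyl (4,4'-(ethane-1,2-diyl)diphenol) | Oc1ccc(CCc2ccc(O)cc2)cc1 | starting material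
8 | 1,2-bis(4-{[(1S)-3,4,4-trimethylcyclopent-2-en-1-yl]oxy}phenyl)ethane | CC1=C[C@@H](Oc2ccc(CCc3ccc(O[C@@H]4C=C(C)C(C)(C)C4)cc3)cc2)CC1(C)C | intermediate
9 | 4,4'-(ethane-1,2-diyl)bis{2-[(1S)-1,5,5-trimethylcyclopent-2-en-1-yl]phenol} | Oc1ccc(CCc2ccc(O)c([C@@]3(C)C=CCC3(C)C)c2)cc1[C@@]1(C)C=CCC1(C)C | intermediate
10 | 4,4'-(ethane-1,2-diyl)bis{2-[(1S)-1,2,2-trimethylcyclopentyl]phenol} | Oc1ccc(CCc2ccc(O)c([C@@]3(C)CCCC3(C)C)c2)cc1[C@@]1(C)CCCC1(C)C | intermediate
11 | 2-iodoxybenzoic acid | O=C1OI(=O)(O)c2ccccc12 | starting material
12 | 5,5'-(ethane-1,2-diyl)bis{3-[(1S)-1,2,2-trimethylcyclopentyl]cyclohexa-3,5-diene-1,2-dione} | O=C1C(=O)C([C@@]2(C)CCCC2(C)C)=CC(CCC2=CC(=O)C(=O)C([C@@]3(C)CCCC3(C)C)=C2)=C1 | intermediate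
13 | 5,5'-(ethane-1,2-diyl)bis{3-[(1S)-1,2,2-trimethylcyclopentyl]benzene-1,2-diol} | CC1(C)CCC[C@]1(C)c1cc(CCc2cc(O)c(O)c([C@@]3(C)CCCC3(C)C)c2)cc(O)c1O | target

Total step count: 8
Longest linear sequence: 8 steps (1 to 13)

Steps most likely to fail

1. Step 5 (double aromatic Claisen rearrangement). What may go wrong: the sigmatropic shift has to form a bond to an alkene carbon that already carries a methyl group and adjoins the gem-dimethyl carbon. At the temperature needed, the allylic C–O bond may instead break heterolytically or by syn-elimination to a cyclopentadiene and the free phenol. The second rearrangement may also stall after the first, or the product may isomerise further by an enolene-type hydrogen shift.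
Fallback, setting out from 6 and 7 and coming back at 10: form the two aryl–C1' bonds by copper-mediated anti-SN2' allylic substitution in place of the sigmatropic shift. Alcohol 6 would be esterified with pyridine-2-carboxylic acid (DCC, DMAP, CH2Cl2) to (1R)-3,4,4-trimethylcyclopent-2-en-1-yl pyridine-2-carboxylate F1, with the carbinol configuration retained. Bis(phenol) 7 would be protected (MOMCl, i-Pr2NEt, CH2Cl2) as 1,2-bis[4-(methoxymethoxy)phenyl]ethane F2 and lithiated ortho to both acetal oxygens (n-BuLi, TMEDA, Et2O, 0 °C). After transmetallation with MgBr2·OEt2 it would be treated with F1 and CuBr·SMe2 in THF at −40 to 0 °C. The picolinate leaving group steers the arylcopper to the distal alkene carbon on the face opposite to the ester, so the (1R)-ester should give 1,2-bis{4-(methoxymethoxy)-3-[(1S)-1,5,5-trimethylcyclopent-2-en-1-yl]phenyl}ethane F3. Hydrogenation (H2, 10% Pd/C, EtOAc) to 1,2-bis{4-(methoxymethoxy)-3-[(1S)-1,2,2-trimethylcyclopentyl]phenyl}ethane F4 and acetal cleavage (HCl, MeOH, 40 °C) would rejoin the route at 10.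

2. Step 4 (double Mitsunobu etherification). What may go wrong: the activated alkoxyphosphonium of this alcohol can ionise to an allyl cation whose far terminus is tertiary. That would erode the configuration at the carbinol carbon and, because two units are joined, feed a meso diastereomer into the later compounds. It could also divert material to a diene by elimination or leave the mono-ether.
Fallback, setting out from 5 and coming back at 8: make the aryl–oxygen bond in place of the alkyl–oxygen bond, so that the carbinol carbon is never activated. Enone 5 would be reduced with (R)-2-methyl-CBS-oxazaborolidine and catecholborane to (1S)-3,4,4-trimethylcyclopent-2-en-1-ol F5. This would be coupled twice with commercial 1,2-bis(4-bromophenyl)ethane by palladium-catalysed C–O cross-coupling ([Pd(allyl)Cl]2, a bulky biaryl di-tert-butylphosphine such as RockPhos, Cs2CO3, toluene, 90 °C). The aryl bromide adds oxidatively to zerovalent palladium, the alkoxide binds the divalent palladium, and reductive elimination leaves the carbinol C–O bond intact. The (1S)-alcohol should therefore give bis(ether) 8 with retention.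

3. Step 7 (two-directional oxidation with 11). What may go wrong: each quinone carries the CH2 linker on the carbon para to the C4 carbonyl and may tautomerise towards a quinone methide. Oxidation may also stop with one ring still a phenol, or the quinones may degrade during work-up.
Fallback, setting out from 10 and coming back at 13: introduce the C3 oxygen by formylation and Dakin oxidation, which bypasses the quinone. Magnesium-mediated ortho-formylation (MgCl2, Et3N, paraformaldehyde, MeCN, reflux) is specific for the free ortho carbon C3 and should give 5,5'-(ethane-1,2-diyl)bis{2-hydroxy-3-[(1S)-1,2,2-trimethylcyclopentyl]benzaldehyde} F6. Dakin oxidation (H2O2, NaOH, THF/H2O, 0 °C, Ar, then dilute HCl) converts each formyl group into a hydroxyl via the aryl formate and would deliver 13 directly.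

Further compounds
F1 | step 5 | (1R)-3,4,4-trimethylcyclopent-2-en-1-yl pyridine-2-carboxylate | O=C(O[C@H]1C=C(C)C(C)(C)C1)c1ccccn1
F2 | step 5 | 1,2-bis[4-(methoxymethoxy)phenyl]ethane | COCOc1ccc(CCc2ccc(OCOC)cc2)cc1
F3 | step 5 | 1,2-bis{4-(methoxymethoxy)-3-[(1S)-1,5,5-trimethylcyclopent-2-en-1-yl]phenyl}ethane | COCOc1ccc(CCc2ccc(OCOC)c([C@@]3(C)C=CCC3(C)C)c2)cc1[C@@]1(C)C=CCC1(C)C
F4 | step 5 | 1,2-bis{4-(methoxymethoxy)-3-[(1S)-1,2,2-trimethylcyclopentyl]phenyl}ethane | COCOc1ccc(CCc2ccc(OCOC)c([C@@]3(C)CCCC3(C)C)c2)cc1[C@@]1(C)CCCC1(C)C
F5 | step 4 | (1S)-3,4,4-trimethylcyclopent-2-en-1-ol | O[C@@H]1C=C(C)C(C)(C)C1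
F6 | step 7 | 5,5'-(ethane-1,2-diyl)bis{2-hydroxy-3-[(1S)-1,2,2-trimethylcyclopentyl]benzaldehyde} | O=Cc1cc(CCc2cc(C=O)c(O)c([C@@]3(C)CCCC3(C)C)c2)cc([C@@]2(C)CCCC2(C)C)c1O
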